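**Retrosynthetic overview**
- The plan rests on ring B, a resorcinol in which the formyl-bearing C3 lies between the two oxygen-bearing carbons C2 and C4, with the carboxyl carbon on C1, H on C5 and CH3 on C6.
- Ring B is cut into a four-carbon vinylketene (C2, C5, C6, C1; from diazo enone 14 by Wolff rearrangement) and the two-carbon ynol silyl ether 18 (C3 with the masked formyl group, C4 with oxygen). This is a Danheiser benzannulation that forms C2–C3, C4–C5 and C1–C2.
- Diazo enone 14 comes from methyl ketone 11 by diazo transfer. Ketone 11 is the ester of acid 9 (Wittig reaction on butane-2,3-dione) with ring A bromide 5 (lateral lithiation and bromination of MOM-protected atraric acid).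
- Ring A is bought intact; ring B is the only ring formed (step 8). Fluoride and then acid release the target.

Key step: step 8

Remark: the target has no stereocentre, so the only stereochemical element on the way is the E-alkene of 8 to 21. Ring B is numbered C1 (ester-bearing) to C6 (methyl-bearing) and ring A is the methyl benzoate ring. The lithium amide bases are taken as purchased solutions.

**Step 1**
Reactants: 1 atraric acid (methyl 2,4-dihydroxy-3,6-dimethylbenzoate)
Product: 3 methyl 2,4-bis(methoxymethoxy)-3,6-dimethylbenzoate, via disodium diphenoxide 2 (not isolated)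
Conditions: NaH, MOMCl, DMF, 0 °C → rt
Reagents that add atoms: chloromethyl methyl ether (MOMCl), COCCl
Why: Williamson etherification of both sodium phenoxides, where full deprotonation in DMF breaks the hydrogen bond of the ester-flanked 2-OH so that both oxygens should be alkylated.

**Step 2**
Reactants: 3 methyl 2,4-bis(methoxymethoxy)-3,6-dimethylbenzoate
Product: 5 methyl 6-(bromomethyl)-2,4-bis(methoxymethoxy)-3-methylbenzoate, via benzylic lithium species 4 (not isolated)
Conditions: LiN(iPr)2, THF, −78 °C; then cannulated into BrCCl2CCl2Br, THF, −78 °C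
Reagents that add atoms: 1,2-dibromo-1,1,2,2-tetrachloroethane, BrC(Cl)(Cl)C(Cl)(Cl)Br
Why: Lateral lithiation of an ortho-toluate followed by electrophilic bromination; only the 6-methyl group is conjugated with the ester and acidic enough for the amide base, so the 3-methyl group and the ring C–H should stay untouched, and inverse addition into excess bromine donor keeps the carbanion away from the bromide being formed.

**Step 3**
Reactants: 6 butane-2,3-dione (in excess); 7 tert-butyl (triphenylphosphoranylidene)acetate
Product: 8 tert-butyl (E)-3-methyl-4-oxopent-2-enoate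
Conditions: CH2Cl2, 0 °C → rt
Reagents that add atoms: none
Why: Wittig olefination of one carbonyl of the symmetrical, activated 1,2-diketone by a stabilized ylide, which should place acetyl and ester trans (E) under the usual control for stabilized ylides, while the excess of diketone suppresses double olefination.

**Step 4**
Reactants: 8 tert-butyl (E)-3-methyl-4-oxopent-2-enoate
Product: 9 (E)-3-methyl-4-oxopent-2-enoic acid
Conditions: CF3CO2H, CH2Cl2, 0 °C → rt
Reagents that add atoms: none
Why: Acidolysis of the tert-butyl ester with loss of isobutene (E1 fragmentation), in which the E-geometry keeps the acid from closing onto the ketone as a lactol.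

**Step 5**
Reactants: 9 (E)-3-methyl-4-oxopent-2-enoic acid; 5 methyl 6-(bromomethyl)-2,4-bis(methoxymethoxy)-3-methylbenzoate
Product: 11 [2-(methoxycarbonyl)-3,5-bis(methoxymethoxy)-4-methylphenyl]methyl (E)-3-methyl-4-oxopent-2-enoate, via potassium carboxylate 10 (not isolated)
Conditions: KHCO3, DMF, rt
Reagents that add atoms: none
Why: SN2 O-alkylation of a carboxylate by a benzylic bromide, with a base too weak to enolize the ketone or isomerize the alkene.

**Step 6**
Reactants: 11 [2-(methoxycarbonyl)-3,5-bis(methoxymethoxy)-4-methylphenyl]methyl (E)-3-methyl-4-oxopent-2-enoate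
Product: 14 [2-(methoxycarbonyl)-3,5-bis(methoxymethoxy)-4-methylphenyl]methyl (E)-5-diazo-3-methyl-4-oxopent-2-enoate, via lithium enolate 12 (not isolated), via trifluoroacetyl diketone 13 (not isolated)
Conditions: LiN(SiMe3)2, THF, −78 °C (ketone added to base); CF3CO2CH2CF3, −78 °C; cold dilute aq HCl work-up; then MsN3, Et3N, H2O (1 equiv), MeCN, rt
Reagents that add atoms: methanesulfonyl azide (MsN3), CS(=O)(=O)N=[N+]=[N-]; 2,2,2-trifluoroethyl trifluoroacetate, O=C(OCC(F)(F)F)C(F)(F)F (its CF3CO group stays only in 13)
Why: Detrifluoroacetylative diazo transfer (a deacylative Regitz-type transfer), in which the kinetic lithium enolate of the methyl ketone is C-trifluoroacetylated in a Claisen condensation and the resulting 1,3-diketone takes the diazo group from the sulfonyl azide with loss of the trifluoroacetyl group as its N-sulfonyl amide, the established entry to α'-diazo enones that avoids dipolar cycloaddition of diazomethane to the activated alkene.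

**Step 7**
Reactants: 15 3,3-diethoxyprop-1-yne
Product: 18 3,3-diethoxy-1-(triisopropylsilyloxy)prop-1-yne, via lithium acetylide 16 (not isolated), via lithium ynolate 17 (not isolated)
Conditions: LiN(SiMe3)2, THF, −78 °C; t-BuOOLi (from t-BuOOH and LiN(SiMe3)2), −78 → 0 °C; iPr3SiOTf, −78 → 0 °C
Reagents that add atoms: tert-butyl hydroperoxide, CC(C)(C)OO; triisopropylsilyl trifluoromethanesulfonate, CC(C)[Si](OS(=O)(=O)C(F)(F)F)(C(C)C)C(C)C
Why: Electrophilic oxygen transfer from lithium tert-butyl peroxide to the lithium acetylide gives the ynolate, which the bulky silyl triflate should capture on oxygen to give the isolable triisopropylsilyl ynol ether (acetylide oxidation and O-silylation).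

**Step 8**
Reactants: 14 diazo enone; 18 3,3-diethoxy-1-(triisopropylsilyloxy)prop-1-yne (1.5 equiv)
Product: 23 [2-(methoxycarbonyl)-3,5-bis(methoxymethoxy)-4-methylphenyl]methyl 3-(diethoxymethyl)-2-hydroxy-6-methyl-4-(triisopropylsilyloxy)benzoate, via vinylketene 19 (not isolated), via vinylcyclobutenone 20 (not isolated), via dienylketene 21 (not isolated), via cyclohexadienone 22 (not isolated)
Conditions: hν (365 nm), degassed ClCH2CH2Cl, base-washed Pyrex, rt; then 80 °C
Reagents that add atoms: none
Why: Irradiation at 365 nm, where the diazo enone absorbs but the meta-dialkoxybenzyl ester chromophore of ring A does not, should expel N2 with migration of the alkenyl group (Wolff rearrangement) to vinylketene 19 with the E-alkene intact. The polarized ynol ether then adds through its acetal-bearing carbon to the ketene carbonyl carbon (C2–C3) and closes C4–C5 to give 4-vinylcyclobutenone 20 ([2+2] cycloaddition); at 80 °C 20 opens by 4π electrocyclic cleavage to dienylketene 21, which closes ring B by thermal 6π electrocyclization (C1–C2) to dienone 22, and enolization gives phenol 23. The closest known reaction type is the Danheiser benzannulation of α'-diazo enones with triisopropylsiloxyalkynes, which gives resorcinol monosilyl ethers; an ester at the ketene terminus combined with an acetal on the alkyne is a new substrate pairing for it. No stereocentre is created, since the sp3 centres of racemic 20 and 22 vanish on aromatization. The selectivity needed is regiochemical: the oxygen lone pair makes the alkyne carbon remote from oxygen the nucleophile, which places the masked formyl carbon between the two oxygens, and the E-enoate turns H rather than the ester inward in the 6π closure. A vinylogous closure of the zwitterion onto C1 would only exchange the silyl group between the two ring B oxygens and would converge after step 9.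

**Step 9**
Reactants: 23 benzannulation product
Product: 24 [2-(methoxycarbonyl)-3,5-bis(methoxymethoxy)-4-methylphenyl]methyl 3-(diethoxymethyl)-2,4-dihydroxy-6-methylbenzoate
Conditions: Bu4NF, AcOH, THF, 0 °C; crude product taken on directly
Reagents that add atoms: none
Why: Fluoride-driven cleavage of the aryl silyl ether (formation of the strong Si–F bond), buffered with acetic acid so that the esters, the acetal and the MOM ethers should be left alone.

**Step 10**
Reactants: 24 desilylated acetal
Product: 25 [3,5-dihydroxy-2-(methoxycarbonyl)-4-methylphenyl]methyl 3-formyl-2,4-dihydroxy-6-methylbenzoate (target)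
Conditions: 3 M aq HCl, MeOH/THF, 40 °C
Reagents that add atoms: water, O
Why: Acid-catalysed acetal hydrolysis and transacetalization of the two MOM ethers to methanol (formaldehyde leaves as dimethoxymethane and cannot alkylate ring A); the benzylic ester oxygen sits meta to both ring A oxygens and should not ionize, and the hindered, hydrogen-bonded benzoate should resist methanolysis.

**Compound list**
1 | atraric acid (methyl 2,4-dihydroxy-3,6-dimethylbenzoate) | COC(=O)c1c(C)cc(O)c(C)c1O | starting material
2 | disodium 4-(methoxycarbonyl)-2,5-dimethylbenzene-1,3-diolate | COC(=O)c1c(C)cc([O-])c(C)c1[O-].[Na+].[Na+] | intermediate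
3 | methyl 2,4-bis(methoxymethoxy)-3,6-dimethylbenzoate | COC(=O)c1c(C)cc(OCOC)c(C)c1OCOC | intermediate
4 | [2-(methoxycarbonyl)-3,5-bis(methoxymethoxy)-4-methylbenzyl]lithium | [Li]Cc1cc(OCOC)c(C)c(OCOC)c1C(=O)OC | intermediate
5 | methyl 6-(bromomethyl)-2,4-bis(methoxymethoxy)-3-methylbenzoate | BrCc1cc(OCOC)c(C)c(OCOC)c1C(=O)OC | intermediate
6 | butane-2,3-dione | CC(=O)C(C)=O | starting material
7 | tert-butyl (triphenylphosphoranylidene)acetate | CC(C)(C)OC(=O)C=P(c1ccccc1)(c1ccccc1)c1ccccc1 | starting material
8 | tert-butyl (E)-3-methyl-4-oxopent-2-enoate | CC(=O)/C(C)=C/C(=O)OC(C)(C)C | intermediate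
9 | (E)-3-methyl-4-oxopent-2-enoic acid | CC(=O)/C(C)=C/C(=O)O | intermediate
10 | potassium (E)-3-methyl-4-oxopent-2-enoate | CC(=O)/C(C)=C/C(=O)[O-].[K+] | intermediate
11 | [2-(methoxycarbonyl)-3,5-bis(methoxymethoxy)-4-methylphenyl]methyl (E)-3-methyl-4-oxopent-2-enoate | CC(=O)/C(C)=C/C(=O)OCc1cc(OCOC)c(C)c(OCOC)c1C(=O)OC | intermediate
12 | lithium (E)-5-{[2-(methoxycarbonyl)-3,5-bis(methoxymethoxy)-4-methylphenyl]methoxy}-3-methyl-5-oxopenta-1,3-dien-2-olate | C=C([O-])/C(C)=C/C(=O)OCc1cc(OCOC)c(C)c(OCOC)c1C(=O)OC.[Li+] | intermediate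
13 | [2-(methoxycarbonyl)-3,5-bis(methoxymethoxy)-4-methylphenyl]methyl (E)-7,7,7-trifluoro-3-methyl-4,6-dioxohept-2-enoate | O=C(CC(=O)/C(C)=C/C(=O)OCc1cc(OCOC)c(C)c(OCOC)c1C(=O)OC)C(F)(F)F | intermediate
14 | [2-(methoxycarbonyl)-3,5-bis(methoxymethoxy)-4-methylphenyl]methyl (E)-5-diazo-3-methyl-4-oxopent-2-enoate | [N-]=[N+]=CC(=O)/C(C)=C/C(=O)OCc1cc(OCOC)c(C)c(OCOC)c1C(=O)OC | intermediate
15 | 3,3-diethoxyprop-1-yne | C#CC(OCC)OCC | starting material
16 | (3,3-diethoxyprop-1-yn-1-yl)lithium | [Li]C#CC(OCC)OCC | intermediate
17 | lithium 3,3-diethoxyprop-1-yn-1-olate | CCOC(OCC)C#C[O-].[Li+] | intermediate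
18 | 3,3-diethoxy-1-(triisopropylsilyloxy)prop-1-yne | CCOC(OCC)C#CO[Si](C(C)C)(C(C)C)C(C)C | intermediate
19 | [2-(methoxycarbonyl)-3,5-bis(methoxymethoxy)-4-methylphenyl]methyl (2E)-3-methyl-5-oxopenta-2,4-dienoate (vinylketene) | O=C=C/C(C)=C/C(=O)OCc1cc(OCOC)c(C)c(OCOC)c1C(=O)OC | intermediate
20 | [2-(methoxycarbonyl)-3,5-bis(methoxymethoxy)-4-methylphenyl]methyl (E)-3-[3-(diethoxymethyl)-4-oxo-2-(triisopropylsilyloxy)cyclobut-2-en-1-yl]but-2-enoate (racemic) | CCOC(OCC)C1=C(O[Si](C(C)C)(C(C)C)C(C)C)C(/C(C)=C/C(=O)OCc2cc(OCOC)c(C)c(OCOC)c2C(=O)OC)C1=O | intermediate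
21 | [2-(methoxycarbonyl)-3,5-bis(methoxymethoxy)-4-methylphenyl]methyl (2E,4E)-6-(diethoxymethyl)-3-methyl-7-oxo-5-(triisopropylsilyloxy)hepta-2,4,6-trienoate (dienylketene) | CCOC(OCC)C(=C=O)/C(O[Si](C(C)C)(C(C)C)C(C)C)=C\C(C)=C\C(=O)OCc1cc(OCOC)c(C)c(OCOC)c1C(=O)OC | intermediate
22 | [2-(methoxycarbonyl)-3,5-bis(methoxymethoxy)-4-methylphenyl]methyl 3-(diethoxymethyl)-6-methyl-2-oxo-4-(triisopropylsilyloxy)cyclohexa-3,5-diene-1-carboxylate (racemic) | CCOC(OCC)C1=C(O[Si](C(C)C)(C(C)C)C(C)C)C=C(C)C(C(=O)OCc2cc(OCOC)c(C)c(OCOC)c2C(=O)OC)C1=O | intermediate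
23 | [2-(methoxycarbonyl)-3,5-bis(methoxymethoxy)-4-methylphenyl]methyl 3-(diethoxymethyl)-2-hydroxy-6-methyl-4-(triisopropylsilyloxy)benzoate | CCOC(OCC)c1c(O[Si](C(C)C)(C(C)C)C(C)C)cc(C)c(C(=O)OCc2cc(OCOC)c(C)c(OCOC)c2C(=O)OC)c1O | intermediate
24 | [2-(methoxycarbonyl)-3,5-bis(methoxymethoxy)-4-methylphenyl]methyl 3-(diethoxymethyl)-2,4-dihydroxy-6-methylbenzoate | CCOC(OCC)c1c(O)cc(C)c(C(=O)OCc2cc(OCOC)c(C)c(OCOC)c2C(=O)OC)c1O | intermediate
25 | [3,5-dihydroxy-2-(methoxycarbonyl)-4-methylphenyl]methyl 3-formyl-2,4-dihydroxy-6-methylbenzoate | COC(=O)c1c(COC(=O)c2c(C)cc(O)c(C=O)c2O)cc(O)c(C)c1O | target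

**Step count**
Total: 10 steps. Longest linear sequence: 7 steps (steps 1, 2, 5, 6, 8, 9, 10 from atraric acid; equally steps 3, 4, 5, 6, 8, 9, 10 from butane-2,3-dione).

**Steps most likely to fail**

1. Step 8. Photoisomerization of the enoate double bond could turn the ester inward, which would slow the 6π closure or open an oxa-6π closure onto the ester carbonyl. Residual light absorption by ring A could trigger cleavage of the benzylic C–O bond. The electron-poor ketene could also dimerize or be trapped faster than it adds to the ynol ether.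
 Fallback: it sets out from bromide 5 and comes back at target 25, placing the formyl carbon by directed ortho-metalation before the two rings are joined. Orcinol F1 is converted with NaH and MOMCl in DMF into 1,3-bis(methoxymethoxy)-5-methylbenzene F2. n-BuLi and TMEDA in THF at 0 °C metalate the position between the two MOM ethers to give [2,6-bis(methoxymethoxy)-4-methylphenyl]lithium F3, and DMF converts it into lithium (dimethylamino)[2,6-bis(methoxymethoxy)-4-methylphenyl]methanolate F4. This adduct masks the aldehyde while s-BuLi and TMEDA at −78 °C metalate the position between a MOM ether and the methyl group, giving lithium (dimethylamino)[3-lithio-2,6-bis(methoxymethoxy)-4-methylphenyl]methanolate F5. Carbon dioxide and acidic work-up then deliver 3-formyl-2,4-bis(methoxymethoxy)-6-methylbenzoic acid F6. Alkylation of F6 with 5 (KHCO3, DMF, rt) gives [2-(methoxycarbonyl)-3,5-bis(methoxymethoxy)-4-methylphenyl]methyl 3-formyl-2,4-bis(methoxymethoxy)-6-methylbenzoate F7, and 3 M aq HCl in MeOH/THF at 40 °C removes the four MOM groups to give 25.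

2. Step 6. Michael addition of the lithium enolate to the 4-oxo-enoate of ketone 11 that is not yet deprotonated, or deprotonation at the vinylic methyl group, could consume material before trifluoroacetylation.
 Fallback: it sets out from 11 and comes back at 14 without an enolate and without a sulfonyl azide. Soft enolization (Me3SiOTf, Et3N, CH2Cl2, −20 °C) gives [2-(methoxycarbonyl)-3,5-bis(methoxymethoxy)-4-methylphenyl]methyl (E)-3-methyl-4-(trimethylsilyloxy)penta-2,4-dienoate F8. NBS in THF at −78 °C brominates the terminal carbon to give [2-(methoxycarbonyl)-3,5-bis(methoxymethoxy)-4-methylphenyl]methyl (E)-5-bromo-3-methyl-4-oxopent-2-enoate F9. N,N'-Ditosylhydrazine and DBU in THF at 0 °C convert F9 into 14 by N-alkylation and two sulfinate eliminations.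

3. Step 2. Alkylation of the benzylic carbanion by the bromide as it forms (Wurtz-type coupling), or proton transfer from the more acidic bromide to the carbanion, could divert material to dimers and over-brominated products.
 Fallback: it sets out from 3 and comes back at 5 by forming a C–O bond at the carbanion stage, so that the trapped product is not an electrophile. Carbanion 4, made as in step 2, is quenched at −78 °C with bis(trimethylsilyl) peroxide to give methyl 2,4-bis(methoxymethoxy)-3-methyl-6-[(trimethylsilyloxy)methyl]benzoate F10. F10 is taken on crude and treated with Ph3PBr2 in CH2Cl2 at 0 °C, which exchanges the silyl ether directly for bromide and gives 5 without passing through the free hydroxy ester that would lactonize to the phthalide.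

**Further compounds**
F1 | step 8 | orcinol (5-methylbenzene-1,3-diol) | Cc1cc(O)cc(O)c1
F2 | step 8 | 1,3-bis(methoxymethoxy)-5-methylbenzene | COCOc1cc(C)cc(OCOC)c1
F3 | step 8 | [2,6-bis(methoxymethoxy)-4-methylphenyl]lithium | [Li]c1c(OCOC)cc(C)cc1OCOC
F4 | step 8 | lithium (dimethylamino)[2,6-bis(methoxymethoxy)-4-methylphenyl]methanolate | [Li+].[O-]C(N(C)C)c1c(OCOC)cc(C)cc1OCOC
F5 | step 8 | lithium (dimethylamino)[3-lithio-2,6-bis(methoxymethoxy)-4-methylphenyl]methanolate | [Li+].[O-]C(N(C)C)c1c(OCOC)cc(C)c([Li])c1OCOC
F6 | step 8 | 3-formyl-2,4-bis(methoxymethoxy)-6-methylbenzoic acid | COCOc1cc(C)c(C(=O)O)c(OCOC)c1C=O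
F7 | step 8 | [2-(methoxycarbonyl)-3,5-bis(methoxymethoxy)-4-methylphenyl]methyl 3-formyl-2,4-bis(methoxymethoxy)-6-methylbenzoate | COCOc1cc(C)c(C(=O)OCc2cc(OCOC)c(C)c(OCOC)c2C(=O)OC)c(OCOC)c1C=O
F8 | step 6 | [2-(methoxycarbonyl)-3,5-bis(methoxymethoxy)-4-methylphenyl]methyl (E)-3-methyl-4-(trimethylsilyloxy)penta-2,4-dienoate | C=C(O[Si](C)(C)C)/C(C)=C/C(=O)OCc1cc(OCOC)c(C)c(OCOC)c1C(=O)OC
F9 | step 6 | [2-(methoxycarbonyl)-3,5-bis(methoxymethoxy)-4-methylphenyl]methyl (E)-5-bromo-3-methyl-4-oxopent-2-enoate | BrCC(=O)/C(C)=C/C(=O)OCc1cc(OCOC)c(C)c(OCOC)c1C(=O)OC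
F10 | step 2 | methyl 2,4-bis(methoxymethoxy)-3-methyl-6-[(trimethylsilyloxy)methyl]benzoate | C[Si](C)(C)OCc1cc(OCOC)c(C)c(OCOC)c1C(=O)OC
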